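In the elm run, at its last reading, D stands at 25.1 % while G has lost 86.5 % of the charge, so D is far less than what left G. That gap is what to watch on repeating this flask.

| flask | G | remark | time |
|---|---|---|---|
| elm | 20 mM | the very flask that is asked about, followed so far |  |
| maple | 13 mM | run made earlier |  |
| flask | 20 mM |  | 12 min |

- elm (time / min: D / %, G / %): 0.667: 17.5, 42.5; 1.00: 21.6, 31.4; 1.50: 24.2, 22.5; 2.50: 25.1, 13.5
- maple (time / min: D / %, G / %): 0.667: 18.4, 50.8; 1.33: 26.6, 30.8; 4.00: 27.9, 8.6; 8.00: 18.9, 4.6

(readings scatter by 0.5 percentage points)

- the best time, 12 min at the latest, for D
- the amount of D, in percent of the G charged, at that time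



I build the flask up one process at a time. Counting the step G to D by itself, D equals what G has lost and keeps rising, so this reckoning puts the best time at 12 min. A side path for G lowers the height. The selectivity, the share of used G found as D, is 0.304 at the first elm reading and 0.374 at the first maple reading. It is lower at the higher charge, so I take the side path to be of higher order in [G]. In this reckoning D still only rises.

The peak comes with the third process, a loss of D itself. Late in maple, with G down to 8.6 %, D falls from 27.9 % to 18.9 %. That gives 7.12 min, the loss half-life of D: the time D takes to halve net, with what G still supplies left in, as read from these scattered readings.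

Over the last 1.00 min of elm, this half-life puts the loss at 2.4 percentage points. D still gained 0.9 points, so by this reckoning G supplied 3.3 points out of the 9 points it lost, a share of 0.372. With that share and that loss held, D in elm stops rising when G's fall over that length of time reaches 6.6 points. The interval before, scaled to the same length, shows 18 points. Continuing that decay, I place the peak at 2.34 min, with D a little above the 25.1 % of the last elm reading.

The forecast gives 2.5 min (2.1 min to 3.1 min) and 25.3 % (24.7 % to 26 %), saying “the peak lies near 2.5 min, barely above the last reading”, a later time than mine.

The flask gives 25.8 % at 2.39 min.

    2 G → E (k = 33.1 M⁻¹ min⁻¹)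
    J ⇌ Q (K = 9.80, k = 3.66 min⁻¹)
    D ⇌ J (K = 1.36, k = 0.162 min⁻¹)
    G ⇌ D (K = 5.92, k = 0.438 min⁻¹)

From that peak, the loss half-life carries D to 10.1 % at 12 min, and the flask holds 9.63 %. The neighbouring flask is the same charge read at 3.0 min. The same reckoning, over the time since the peak, gives 24.3 %. That neighbouring flask holds more D than this reckoning gives, namely 25.4 %, with G still at 10.4 %.

The readings were generated by integration from invented constants; scatter was added.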